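**Plan**

1. Feature used: in the cyclohexane (C1 carries the side chain, C2 a methyl, C3 and C5 are C(Me)OH, C4 is CHOAc, C6 is CHOH) the oxygens on C3 and C6 are 1,4-cis and all four oxygens face away from the C1/C2 carbon substituents. This is the imprint of an O–O bridge laid across a C3=C4–C5=C6 ring diene.
2. Cuts, in retrosynthetic order: the C4 acetate and a C6 silyl ether; C4–O/C5–O (osmylation of C4=C5); the O–O bond; C3–O and C6–O together (singlet-oxygen [4+2]); C10–C11 (Suzuki–Miyaura); C9=C10 (chromium olefination); C7=C8 (Wittig); ring bonds C1–C6 and C2–C3 (pyrone Diels–Alder with loss of CO2).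
3. Forward: the carbocycle is made first from an alkoxybutenolide and 4,6-dimethyl-2-pyrone, and its lactone becomes C2–CH3 and C1–CH2OH. The chain is grown from C7 to C10 and joined to a ready-made pyrone vinyl iodide. The 2,3-dioxabicyclo[2.2.2]octene ring closes last, on the complete triene–pyrone, and is then opened and oxidised further.
4. Stereochemistry: C1/C2 come from cycloaddition anti to the menthyloxy group of a (5S)-alkoxybutenolide (cis by suprafacial addition). C3/C6 come from O2 attack anti to the C1/C2 substituents, and C4/C5 from osmylation directed by the C3 hydroxyl. The three E-alkenes come from a stabilised Wittig reagent, an E-selective chromium olefination and a stereoretentive cross-coupling.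

Key step: step 17

Numbering: ring C1–C6 as above; chain C7 (on C1) to C12 (on the pyrone), with methyls on C8 and C12.
Remark: C1/C2 of the target require the (5S)-menthyloxybutenolide. Taking the familiar crystalline butenolide from (−)-menthol as (5R), the (5S) compound is its mirror image from (+)-menthol, so (+)-menthol is the auxiliary; (−)-menthol would lead to the enantiomer.

**Route**

Step 1
Reactants: 1 furfural
Product: 2 5-hydroxyfuran-2(5H)-one (racemic)
Conditions: O2, rose bengal (cat.), MeOH, visible light, rt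
Reagents that add atoms: oxygen, O=O
Why: Sensitised singlet oxygen adds [4+2] to the furan and methanol cleaves the resulting endoperoxide with loss of the formyl carbon as methyl formate, the standard photo-oxygenation of furfural to the γ-hydroxybutenolide.

Step 2
Reactants: 2 5-hydroxyfuran-2(5H)-one; 3 (+)-menthol
Product: 4 (5S)-5-{[(1S,2R,5S)-5-methyl-2-(propan-2-yl)cyclohexyl]oxy}furan-2(5H)-one
Conditions: CSA (cat.), toluene, reflux, Dean–Stark; crystallisation from petroleum ether, acid re-equilibration of the mother liquor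
Reagents that add atoms: none
Why: Acid-catalysed acetalisation of the pseudo-acid gives both C5 epimers, which interconvert under acid, so crystallisation of the (5S) epimer with recycling of the mother liquor should funnel the material to one diastereomer.

Step 3
Reactants: 4 (5S)-5-menthyloxyfuran-2(5H)-one; 5 4,6-dimethyl-2H-pyran-2-one (3 equiv)
Product: 7 (3S,3aS,7aS)-5,7-dimethyl-3-{[(1S,2R,5S)-menthyl]oxy}-3a,7a-dihydro-2-benzofuran-1(3H)-one, via CO2-bridged cycloadduct 6 (not isolated)
Conditions: toluene, BHT, argon, sealed tube, 140–150 °C; excess 5 recovered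
Reagents that add atoms: none
Why: Normal-demand Diels–Alder reaction of the 2-pyrone followed by retro-[4+2] loss of CO2, in which the nucleophilic unsubstituted C3 of the pyrone should bond to the β-carbon of the butenolide and the methyl-bearing C6 to the α-carbon, while suprafacial addition anti to the menthyloxy group sets ring C1 and C2 cis and in the required absolute sense.

Step 4
Reactants: 7 menthyloxy lactone
Product: 8 (3aS,7aS)-5,7-dimethyl-3a,7a-dihydro-2-benzofuran-1(3H)-one
Conditions: NaBH4 (excess), KOH, EtOH/H2O, 0 °C to rt; then 2 M HCl to pH 2, rt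
Reagents that add atoms: potassium hydroxide, [K+].[OH-] (its oxygen becomes one of the two carboxylate oxygens and is retained in part as the lactone carbonyl oxygen)
Why: Hydroxide opens the acylal-type lactone to the carboxylate and the C7 aldehyde with loss of menthol, borohydride already present should reduce the aldehyde faster than it enolises, and acidification closes the γ-lactone (reductive removal of a γ-alkoxy group from a butyrolactone) without touching C1 or C2.

Step 5
Reactants: 8 cis-fused lactone
Product: 9 (3aS,7aS)-5,7-dimethyl-1,3,3a,7a-tetrahydro-2-benzofuran-1-ol (anomer mixture)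
Conditions: DIBAL-H (1.1 equiv), CH2Cl2, −78 °C; Rochelle salt
Reagents that add atoms: none
Why: Partial reduction of a γ-lactone at −78 °C stops at the tetrahedral aluminium alkoxide, which gives the lactol on work-up.

Step 6
Reactants: 9 lactol
Product: 11 [(1S,6S)-3,5,6-trimethylcyclohexa-2,4-dien-1-yl]methanol, via hydroxy tosylhydrazone 10 (not isolated)
Conditions: TsNHNH2, MeOH, rt; evaporate; catecholborane (3 equiv), CHCl3, 0 °C to rt; NaOAc·3H2O, 60 °C
Reagents that add atoms: none
Why: The lactol condenses through its open hydroxy-aldehyde form, and hydride addition to the C=N bond followed by acetate-induced loss of sulfinate and N2 (catecholborane variant of the Caglioti tosylhydrazone reduction) turns the former lactone carbon into the C2 methyl group under conditions too mild to epimerise C2 or move the diene.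

Step 7
Reactants: 11 dienyl methanol
Product: 13 ethyl (2E)-2-methyl-3-[cis-3,5,6-trimethylcyclohexa-2,4-dien-1-yl]prop-2-enoate (ring stereocentres as in 11), via (1S,6S)-3,5,6-trimethylcyclohexa-2,4-diene-1-carbaldehyde 12 (not isolated)
Conditions: Dess–Martin periodinane, pyridine, CH2Cl2, 0 °C; then Ph3P=C(Me)CO2Et (2 equiv), rt, dark
Reagents that add atoms: ethyl 2-(triphenylphosphoranylidene)propanoate, CCOC(=O)C(C)=P(c1ccccc1)(c1ccccc1)c1ccccc1
Why: Buffered Dess–Martin oxidation gives the sensitive α-branched β,γ-unsaturated aldehyde and the stabilised ylide intercepts it in the same flask in an E-selective Wittig olefination, so the aldehyde is never stored and C1 should not epimerise.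

Step 8
Reactants: 13 enoate
Product: 14 (2E)-2-methyl-3-[cis-3,5,6-trimethylcyclohexa-2,4-dien-1-yl]prop-2-en-1-ol (ring as in 11)
Conditions: DIBAL-H (2.2 equiv), CH2Cl2, −78 °C; Rochelle salt
Reagents that add atoms: none
Why: DIBAL-H reduces an α,β-unsaturated ester by 1,2-addition to the allylic alcohol and leaves the diene untouched.

Step 9
Reactants: 14 allylic alcohol
Product: 15 (2E)-2-methyl-3-[cis-3,5,6-trimethylcyclohexa-2,4-dien-1-yl]prop-2-enal (ring as in 11)
Conditions: Dess–Martin periodinane, pyridine, CH2Cl2, 0 °C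
Reagents that add atoms: none
Why: Dess–Martin oxidation of a primary allylic alcohol is fast and neutral and, unlike MnO2, should not dehydrogenate the cyclohexadiene.

Step 10
Reactants: 15 enal
Product: 16 2-[(1E,3E)-3-methyl-4-(cis-3,5,6-trimethylcyclohexa-2,4-dien-1-yl)buta-1,3-dien-1-yl]-4,4,5,5-tetramethyl-1,3,2-dioxaborolane (ring as in 11)
Conditions: CrCl2 (8 equiv), Cl2CHBpin (2 equiv), LiI (4 equiv), THF, rt, dark
Reagents that add atoms: 2-(dichloromethyl)-4,4,5,5-tetramethyl-1,3,2-dioxaborolane, ClC(Cl)B1OC(C)(C)C(C)(C)O1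
Why: Takai–Utimoto olefination with the geminal dichromium reagent from the dihalomethylboronate adds to the aldehyde and eliminates to the E-alkenylboronate under non-basic conditions that should spare the doubly allylic C1–H.

Step 11
Reactants: 17 diethyl methylmalonate
Product: 18 diethyl 2-(diiodomethyl)-2-methylpropanedioate
Conditions: NaH, Et2O, 0 °C; CHI3, reflux
Reagents that add atoms: iodoform, IC(I)I
Why: C-alkylation of the sodium malonate with iodoform is the established entry to diiodomethyl malonates.

Step 12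
Reactants: 18 diiodomethyl malonate
Product: 19 (2E)-3-iodo-2-methylprop-2-enoic acid
Conditions: KOH, EtOH/H2O, reflux; then HCl
Reagents that add atoms: potassium hydroxide, [K+].[OH-] (one carboxyl oxygen of 19 comes from hydroxide)
Why: Saponification followed by decarboxylative anti-elimination of iodide (Grob-type fragmentation) gives the E-β-iodo acid.

Step 13
Reactants: 19 (E)-3-iodo-2-methylacrylic acid; 20 methyl 2-methyl-3-oxopentanoate
Product: 22 methyl (6E)-7-iodo-2,4,6-trimethyl-3,5-dioxohept-6-enoate (diastereomer and enol mixture), via acyl imidazole 21 (not isolated)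
Conditions: 19, CDI, THF, rt; added at −78 °C to the dianion of 20 (LDA 2.1 equiv, THF, −78 to 0 °C; 2 equiv of dianion); aq. HCl
Reagents that add atoms: none
Why: γ-C-Acylation of a β-keto ester dianion by an acyl imidazole occurs at the more basic terminal carbanion, and the tricarbonyl product is held as its enolate, which should protect the β-iodo enone from conjugate addition.

Step 14
Reactants: 22 triketo ester
Product: 23 4-hydroxy-6-[(1E)-1-iodoprop-1-en-2-yl]-3,5-dimethyl-2H-pyran-2-one
Conditions: DBU (1.5 equiv), toluene, 60 °C; acidic work-up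
Reagents that add atoms: none
Why: Base-mediated enolisation and O-acylation by the methyl ester (lactonisation with loss of methanol) is the standard closure of 3,5-dioxo esters to 4-hydroxy-2-pyrones.

Step 15
Reactants: 23 4-hydroxy-2-pyrone
Product: 24 6-[(1E)-1-iodoprop-1-en-2-yl]-2-methoxy-3,5-dimethyl-4H-pyran-4-one
Conditions: MeOTf (1.2 equiv), CH2Cl2, 0 °C to rt; aq. NaHCO3
Reagents that add atoms: methyl trifluoromethanesulfonate, COS(=O)(=O)C(F)(F)F
Why: A hard methylating agent alkylates the more basic lactone carbonyl oxygen and loss of the 4-OH proton gives the α-methoxy-γ-pyrone, the known regioselective O-methylation of 4-hydroxy-2-pyrones.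

Step 16
Reactants: 16 dienylboronate; 24 pyrone vinyl iodide
Product: 25 2-methoxy-3,5-dimethyl-6-[(2E,4E,6E)-6-methyl-7-(cis-3,5,6-trimethylcyclohexa-2,4-dien-1-yl)hepta-2,4,6-trien-2-yl]-4H-pyran-4-one (ring as in 11)
Conditions: Pd(dppf)Cl2·CH2Cl2 (10 mol %), AsPh3 (20 mol %), Cs2CO3 (3 equiv), degassed DMF/H2O 10:1, rt, dark
Reagents that add atoms: none
Why: Suzuki–Miyaura coupling of an alkenylboronate with an alkenyl iodide proceeds with retention at both partners at room temperature, so the all-E triene should form without base- or heat-induced isomerisation.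

Step 17
Reactants: 25 triene–pyrone cyclohexadiene
Product: 26 C3,C6-endoperoxide of 25 (2,3-dioxabicyclo[2.2.2]oct-5-ene; O–O bridge anti to the C1 side chain and C2 methyl)
Conditions: O2, methylene blue (2 mol %), CH2Cl2, −78 °C, 590–660 nm LED (no light below 500 nm); stopped when 25 is consumed
Reagents that add atoms: oxygen, O=O
Why: Sensitised singlet oxygen acts as a two-atom dienophile and adds suprafacially, in a concerted if asynchronous [4+2] cycloaddition, to the s-cis-locked C3=C4–C5=C6 diene; the closest known reactions are the photo-oxygenation of 1,3-dialkylcyclohexa-1,3-dienes to bicyclic endoperoxides and the same reaction on cyclohexadienes carried by α-methoxy-γ-pyrone polyenes. The six-membered 1,2-dioxine ring closes by cycloaddition, both C–O bonds forming on one face, so that O–O bridges C3 and C6 and C4=C5 remains as the third bridge of the bicycle. C3 and C6 are set together by the face of attack, which is controlled by the cis C1 side chain and C2 methyl group: one of them is pseudoaxial and screens its face, so oxygen should arrive anti to both. The step needs chemoselectivity for the ring diene over [4+2] or ene reaction on the triene (allylic methyls on C8 and C12), and this rests on the ring diene being electron-rich and fixed s-cis while the triene is s-trans and deactivated by conjugation to the pyrone. Low temperature, red light that the triene–pyrone does not absorb, and stopping at full conversion should protect the E-alkenes and the peroxide.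

Step 18
Reactants: 26 endoperoxide
Product: 27 cis-3,6-diol (C3 tertiary OH, C6 secondary OH, C4=C5 retained)
Conditions: thiourea (1.5 equiv), MeOH/CH2Cl2 (wet), 0 °C to rt
Reagents that add atoms: none
Why: Thiourea reduces the O–O bond of bicyclic endoperoxides under neutral conditions without breaking a C–O bond, so both hydroxyls keep the configuration set in step 17.

Step 19
Reactants: 27 cis-diol
Product: 28 C6 triethylsilyl ether of 27 (C3–OH free)
Conditions: TESCl (1.2 equiv), imidazole, DMF, −20 to 0 °C
Reagents that add atoms: chlorotriethylsilane, CC[Si](Cl)(CC)CC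
Why: Silylation distinguishes the secondary C6 hydroxyl from the tertiary C3 hydroxyl, and it removes the hydroxyl closest to the side chain before osmylation.

Step 20
Reactants: 28 C6 silyl ether
Product: 30 3,4,5-triol with C6–OTES (all four ring oxygens on one face), via osmate ester·TMEDA complex 29 (not isolated)
Conditions: OsO4 (1.05 equiv), TMEDA (1.1 equiv), CH2Cl2, −78 °C; then sat. aq. Na2SO3, THF, 45 °C
Reagents that add atoms: osmium tetroxide, O=[Os](=O)(=O)=O
Why: Hydroxyl-directed osmylation, in which the OsO4·TMEDA complex accepts a hydrogen bond from the pseudoaxial C3 hydroxyl and is delivered to the same face of C4=C5 ([3+2] addition), sets C4 and C5 and should favour the allylic-alcohol alkene over the pyrone-deactivated triene, after which sulfite releases the diol.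

Step 21
Reactants: 30 triol
Product: 31 C4 acetate of 30 (C3–OH and C5–OH free, C6–OTES)
Conditions: Ac2O (1.5 equiv), DMAP (0.1 equiv), pyridine, CH2Cl2, 0 °C
Reagents that add atoms: acetic anhydride, CC(=O)OC(C)=O
Why: DMAP-catalysed acylation takes the only secondary hydroxyl (equatorial C4–OH) while the two flanking tertiary hydroxyls react far more slowly.

Step 22
Reactants: 31 acetate silyl ether
Product: 32 amaurone A
Conditions: HF·pyridine, pyridine, THF, 0 °C to rt
Reagents that add atoms: none
Why: Buffered fluoride desilylation cleaves the secondary TES ether without the basic conditions that could move the C4 acetate or harm the methoxypyrone.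

**Compound list**

1 | furfural | O=Cc1ccco1 | starting material
2 | 5-hydroxyfuran-2(5H)-one (racemic) | O=C1C=CC(O)O1 | intermediate
3 | (+)-menthol, (1S,2R,5S)-5-methyl-2-(propan-2-yl)cyclohexan-1-ol | C[C@H]1CC[C@@H]([C@H](C1)O)C(C)C | starting material
4 | (5S)-5-{[(1S,2R,5S)-5-methyl-2-(propan-2-yl)cyclohexyl]oxy}furan-2(5H)-one | O=C1C=C[C@@H](O[C@H]2C[C@@H](C)CC[C@@H]2C(C)C)O1 | intermediate
5 | 4,6-dimethyl-2H-pyran-2-one | CC1=CC(C)=CC(=O)O1 | starting material
6 | CO2-bridged cycloadduct: 1,8-dimethyl-2-oxabicyclo[2.2.2]oct-7-en-3-one cis-fused at C5/C6 to the (S)-menthyloxy-γ-butyrolactone (endo/exo mixture, bridgeheads not specified) | O=C1O[C@H](O[C@H]4C[C@@H](C)CC[C@@H]4C(C)C)[C@H]2C3C(C)=CC(C)(OC3=O)[C@@H]12 | intermediate (not isolated)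
7 | (3S,3aS,7aS)-5,7-dimethyl-3-{[(1S,2R,5S)-menthyl]oxy}-3a,7a-dihydro-2-benzofuran-1(3H)-one | O=C1O[C@H](O[C@H]3C[C@@H](C)CC[C@@H]3C(C)C)[C@H]2C=C(C)C=C(C)[C@@H]12 | intermediate
8 | (3aS,7aS)-5,7-dimethyl-3a,7a-dihydro-2-benzofuran-1(3H)-one | O=C1OC[C@H]2C=C(C)C=C(C)[C@@H]12 | intermediate
9 | (3aS,7aS)-5,7-dimethyl-1,3,3a,7a-tetrahydro-2-benzofuran-1-ol (anomers) | OC1OC[C@H]2C=C(C)C=C(C)[C@@H]12 | intermediate
10 | tosylhydrazone of the open hydroxy-aldehyde form of 9 (C2–CH=N–NHTs, C1–CH2OH, cis) | OC[C@H]1C=C(C)C=C(C)[C@H]1/C=N/NS(=O)(=O)c2ccc(C)cc2 | intermediate (not isolated)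
11 | [(1S,6S)-3,5,6-trimethylcyclohexa-2,4-dien-1-yl]methanol | OC[C@H]1C=C(C)C=C(C)[C@H]1C | intermediate
12 | (1S,6S)-3,5,6-trimethylcyclohexa-2,4-diene-1-carbaldehyde | O=C[C@H]1C=C(C)C=C(C)[C@H]1C | intermediate (not isolated)
13 | ethyl (2E)-2-methyl-3-[cis-3,5,6-trimethylcyclohexa-2,4-dien-1-yl]prop-2-enoate (ring as in 11) | CCOC(=O)/C(C)=C/[C@H]1C=C(C)C=C(C)[C@H]1C | intermediate
14 | (2E)-2-methyl-3-[cis-3,5,6-trimethylcyclohexa-2,4-dien-1-yl]prop-2-en-1-ol (ring as in 11) | OC/C(C)=C/[C@H]1C=C(C)C=C(C)[C@H]1C | intermediate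
15 | (2E)-2-methyl-3-[cis-3,5,6-trimethylcyclohexa-2,4-dien-1-yl]prop-2-enal (ring as in 11) | O=C/C(C)=C/[C@H]1C=C(C)C=C(C)[C@H]1C | intermediate
16 | 2-[(1E,3E)-3-methyl-4-(cis-3,5,6-trimethylcyclohexa-2,4-dien-1-yl)buta-1,3-dien-1-yl]-4,4,5,5-tetramethyl-1,3,2-dioxaborolane (ring as in 11) | CC1(C)OB(/C=C/C(C)=C/[C@H]2C=C(C)C=C(C)[C@H]2C)OC1(C)C | intermediate
17 | diethyl methylmalonate | CCOC(=O)C(C)C(=O)OCC | starting material
18 | diethyl 2-(diiodomethyl)-2-methylpropanedioate | CCOC(=O)C(C)(C(I)I)C(=O)OCC | intermediate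
19 | (2E)-3-iodo-2-methylprop-2-enoic acid | OC(=O)/C(C)=C/I | intermediate
20 | methyl 2-methyl-3-oxopentanoate | CCC(=O)C(C)C(=O)OC | starting material
21 | 1-[(2E)-3-iodo-2-methylprop-2-enoyl]imidazole | O=C(/C(C)=C/I)n1ccnc1 | intermediate (not isolated)
22 | methyl (6E)-7-iodo-2,4,6-trimethyl-3,5-dioxohept-6-enoate | COC(=O)C(C)C(=O)C(C)C(=O)/C(C)=C/I | intermediate
23 | 4-hydroxy-6-[(1E)-1-iodoprop-1-en-2-yl]-3,5-dimethyl-2H-pyran-2-one | CC1=C(O)C(C)=C(/C(C)=C/I)OC1=O | intermediate
24 | 6-[(1E)-1-iodoprop-1-en-2-yl]-2-methoxy-3,5-dimethyl-4H-pyran-4-one | COc1oc(/C(C)=C/I)c(C)c(=O)c1C | intermediate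
25 | 2-methoxy-3,5-dimethyl-6-[(2E,4E,6E)-6-methyl-7-(cis-3,5,6-trimethylcyclohexa-2,4-dien-1-yl)hepta-2,4,6-trien-2-yl]-4H-pyran-4-one (ring as in 11) | COc1oc(/C(C)=C/C=C/C(C)=C/[C@@H]2[C@H](C)C(C)=CC(C)=C2)c(C)c(=O)c1C | intermediate
26 | C3,C6-endoperoxide of 25 (2,3-dioxabicyclo[2.2.2]oct-5-ene, O–O anti to the C1 chain and C2 methyl) | COc1oc(/C(C)=C/C=C/C(C)=C/[C@@H]2[C@H](C)[C@@](C)(OO3)C=C(C)[C@H]23)c(C)c(=O)c1C | intermediate
27 | cis-3,6-diol (cyclohex-4-ene; both OH anti to the C1 chain and C2 methyl) | COc1oc(/C(C)=C/C=C/C(C)=C/[C@@H]2[C@H](C)[C@@](C)(O)C=C(C)[C@H]2O)c(C)c(=O)c1C | intermediate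
28 | C6 triethylsilyl ether of 27 | COc1oc(/C(C)=C/C=C/C(C)=C/[C@@H]2[C@H](C)[C@@](C)(O)C=C(C)[C@H]2O[Si](CC)(CC)CC)c(C)c(=O)c1C | intermediate
29 | osmate(VI) ester of 28 across C4–O/C5–O, TMEDA complex | COc1oc(/C(C)=C/C=C/C(C)=C/[C@@H]2[C@H](C)[C@@](C)(O)[C@H]3O[Os](=O)(=O)O[C@@]3(C)[C@H]2O[Si](CC)(CC)CC)c(C)c(=O)c1C.CN(C)CCN(C)C | intermediate (not isolated)
30 | 3,4,5-triol with C6–OTES (all four ring oxygens cis) | COc1oc(/C(C)=C/C=C/C(C)=C/[C@@H]2[C@H](C)[C@@](C)(O)[C@@H](O)[C@@](C)(O)[C@H]2O[Si](CC)(CC)CC)c(C)c(=O)c1C | intermediate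
31 | C4 acetate of 30 | COc1oc(/C(C)=C/C=C/C(C)=C/[C@@H]2[C@H](C)[C@@](C)(O)[C@@H](OC(C)=O)[C@@](C)(O)[C@H]2O[Si](CC)(CC)CC)c(C)c(=O)c1C | intermediate
32 | amaurone A (ring 1R,2S,3R,4R,5S,6S in the numbering above) | COc1oc(/C(C)=C/C=C/C(C)=C/[C@@H]2[C@H](C)[C@@](C)(O)[C@@H](OC(C)=O)[C@@](C)(O)[C@H]2O)c(C)c(=O)c1C | target

**Count**

Total steps: 22. Longest linear sequence: 17 steps (steps 1–10 and 16–22, from furfural); the pyrone branch is steps 11–15.

**Steps most likely to fail**

Step 3. The cycloaddition may be too slow at temperatures the product tolerates, and the product diene may then undergo a hydrogen shift or a second cycloaddition; regiocontrol could also be incomplete. Fallback, from 4 back to 7: the ring would be built with a 1-alkoxy-3-silyloxy diene in place of the pyrone. Kinetic silylation (LDA, TMSCl, THF, −78 °C) of commercial 4-methoxypent-3-en-2-one gives 4-methoxy-2-(trimethylsilyloxy)penta-1,3-diene F1. Its [4+2] addition to 4 (toluene, 80–110 °C), again anti to the menthyloxy group and with the CH2 terminus on the β-carbon, gives the silyl enol ether cycloadduct F2. Dilute acid removes the silyl group and methanol to give the cis-fused 3-methylcyclohexenone lactone F3. Kinetic α′-deprotonation (LiHMDS, −78 °C) and PhNTf2 give the cross-conjugated dienyl triflate F4, and Negishi methylation (MeZnCl, Pd(PPh3)4, THF) installs the C5 methyl group and returns lactone 7.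

Step 17. Ene oxygenation or cycloaddition on the triene, or sensitised E/Z isomerisation, may compete with addition to the ring diene. Fallback, from 15 back to 27: the cycloaddition would be moved to the enal, whose only other alkene is deactivated by the aldehyde. Photo-oxygenation under the same conditions gives the enal endoperoxide F5, thiourea gives the enal cis-diol F6, and Takai–Utimoto borylative olefination gives the dienylboronate diol F7. Suzuki–Miyaura coupling of F7 with 24 under the conditions of step 16 returns diol 27.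

Step 20. Osmylation of the triene may compete with the directed reaction, and release of the diol from the stable osmate may be incomplete. Fallback, from 13 back to 30: all ring oxygens would be installed while the side chain is still the electron-poor enoate. Photo-oxygenation of 13 gives the enoate endoperoxide F8, thiourea the enoate cis-diol F9, and TESCl the C6 silyl ether F10. OsO4·TMEDA gives the osmate ester complex F11 and sulfite the enoate triol F12. DIBAL-H (excess) gives the allylic alcohol F13, MnO2 the enal F14 (only the allylic hydroxyl is oxidised), and Takai–Utimoto olefination the dienylboronate triol F15. Suzuki–Miyaura coupling of F15 with 24 returns triol 30.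

**Further compounds**

F1 | step 3 | 4-methoxy-2-(trimethylsilyloxy)penta-1,3-diene | C=C(O[Si](C)(C)C)C=C(C)OC
F2 | step 3 | silyl enol ether cycloadduct of F1 and 4 (cis-fused, epimers at the methoxy-bearing carbon) | O=C1O[C@H](O[C@H]3C[C@@H](C)CC[C@@H]3C(C)C)[C@H]2CC(O[Si](C)(C)C)=CC(C)(OC)[C@@H]12
F3 | step 3 | cis-fused 3-menthyloxy-7-methyl-3a,4-dihydro-2-benzofuran-1,5(3H,7aH)-dione (configuration as in 7) | O=C1O[C@H](O[C@H]3C[C@@H](C)CC[C@@H]3C(C)C)[C@H]2CC(=O)C=C(C)[C@@H]12
F4 | step 3 | dienyl triflate of F3 (triflate on ring C5) | O=C1O[C@H](O[C@H]3C[C@@H](C)CC[C@@H]3C(C)C)[C@H]2C=C(OS(=O)(=O)C(F)(F)F)C=C(C)[C@@H]12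
F5 | step 17 | C3,C6-endoperoxide of enal 15 | O=C/C(C)=C/[C@@H]2[C@H](C)[C@@](C)(OO3)C=C(C)[C@H]23
F6 | step 17 | cis-3,6-diol enal | O=C/C(C)=C/[C@@H]2[C@H](C)[C@@](C)(O)C=C(C)[C@H]2O
F7 | step 17 | (1E,3E)-dienylboronate of the cis-3,6-diol | CC1(C)OB(/C=C/C(C)=C/[C@@H]2[C@H](C)[C@@](C)(O)C=C(C)[C@H]2O)OC1(C)C
F8 | step 20 | C3,C6-endoperoxide of enoate 13 | CCOC(=O)/C(C)=C/[C@@H]2[C@H](C)[C@@](C)(OO3)C=C(C)[C@H]23
F9 | step 20 | cis-3,6-diol enoate | CCOC(=O)/C(C)=C/[C@@H]2[C@H](C)[C@@](C)(O)C=C(C)[C@H]2O
F10 | step 20 | C6 triethylsilyl ether of F9 | CCOC(=O)/C(C)=C/[C@@H]2[C@H](C)[C@@](C)(O)C=C(C)[C@H]2O[Si](CC)(CC)CC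
F11 | step 20 | osmate(VI) ester of F10, TMEDA complex | CCOC(=O)/C(C)=C/[C@@H]2[C@H](C)[C@@](C)(O)[C@H]3O[Os](=O)(=O)O[C@@]3(C)[C@H]2O[Si](CC)(CC)CC.CN(C)CCN(C)C
F12 | step 20 | enoate 3,4,5-triol with C6–OTES | CCOC(=O)/C(C)=C/[C@@H]2[C@H](C)[C@@](C)(O)[C@@H](O)[C@@](C)(O)[C@H]2O[Si](CC)(CC)CC
F13 | step 20 | allylic alcohol from F12 | OC/C(C)=C/[C@@H]2[C@H](C)[C@@](C)(O)[C@@H](O)[C@@](C)(O)[C@H]2O[Si](CC)(CC)CC
F14 | step 20 | enal from F13 | O=C/C(C)=C/[C@@H]2[C@H](C)[C@@](C)(O)[C@@H](O)[C@@](C)(O)[C@H]2O[Si](CC)(CC)CC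
F15 | step 20 | (1E,3E)-dienylboronate from F14 | CC1(C)OB(/C=C/C(C)=C/[C@@H]2[C@H](C)[C@@](C)(O)[C@@H](O)[C@@](C)(O)[C@H]2O[Si](CC)(CC)CC)OC1(C)C
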